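**Plan**

- Cuts, in retrosynthetic order: the lactone O6–C12 bond and the C8 ester C–O bond; the ring bond C7–C8, traded for the O–C13 bond of a thirteen-membered cyclic diallylic ether (O bridging C8 and C13); that ether's O–C8 bond; then C11–C13, C6–C7, C10–C1 and C3–C4 of the open chain.
- Enabling feature: in the ten-membered ring C1–C10, the unit C8(OH)–C7–C11(=C13H2) is a homoallylic alcohol whose carbinol carbon C8 is allylic to the ring olefin C9=C10. This is the retron of a [2,3]-Wittig shift.
- Forward: Negishi coupling (C3–C4) and alkenyllithium acylation (C10–C1) give the C8→C6 chain; alkynylation (C6–C7) and hydroxymethyl Stille coupling (C11–C13) extend it. The thirteen-membered ether is closed at O–C8, contracted to the ten-membered carbocycle (C7–C8), and the γ-lactone ring closes last.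
- Stereochemistry: the three ring-cis trisubstituted olefins come from hydroxyl-directed trans-hydroalumination/iodination of three alkynols, followed by couplings with retention. C1 (S) comes from a CBS reduction and C6 (R) from a ligand-controlled alkynylation. C7 and C8 are set in the sigmatropic step by the C7=C11 geometry and by C6. The ester stereocentre is bought as (S)-2-methylbutanoic acid.

Key step: step 21

Remarks
- Locants C1–C15 are those of the target (ring C1–C10, C11=C13H2 on C7, C12 lactone carbonyl, C14 methyl on C10, C15 hydroxymethyl on C4) and are kept for all intermediates; TBS = tert-butyldimethylsilyl, TES = triethylsilyl, PMB = 4-methoxybenzyl.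
- Assumption: (S,S)-ProPhenol is taken to deliver the acetylide to the Si face of enal 22 (giving 6R); if the sense is opposite, the (R,R) ligand is used with no other change.
- (3-Ethoxy-3-oxopropyl)zinc bromide (THF solution) and (tributylstannyl)methanol are treated as purchased reagents.

**Route**

Step 1
Reactants: 1 but-2-yn-1-ol
Product: 3 (2Z)-3-iodobut-2-en-1-ol, via cyclic alkenylalanate 2 (not isolated)
Conditions: NaAlH2(OCH2CH2OMe)2 (Red-Al), THF, 0 °C→rt; then I2, THF, −78 °C
Reagents that add atoms: iodine, II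
Why: Hydroxyl-directed trans-hydroalumination of a propargylic alcohol puts aluminium on the distal alkyne carbon and iodinolysis with retention gives the (Z)-3-iodo allylic alcohol, so the carbon that later replaces iodine (C1) will sit cis to C8 as the ring-cis C9=C10 requires.

Step 2
Reactants: 3 (2Z)-3-iodobut-2-en-1-ol
Product: 5 1-({[(2Z)-3-iodobut-2-en-1-yl]oxy}methyl)-4-methoxybenzene, via sodium alkoxide 4 (not isolated)
Conditions: NaH, DMF, 0 °C; then 4-methoxybenzyl chloride, Bu4NI (cat.), 0 °C→rt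
Reagents that add atoms: 4-methoxybenzyl chloride, COc1ccc(CCl)cc1
Why: Williamson etherification puts on O8 a benzyl-type ether that survives the later iodine–lithium exchange (a silyl ether would undergo a 1,4 O→C silyl shift) and can be removed oxidatively beside silyl ethers.

Step 3
Reactants: 6 prop-2-yn-1-ol
Product: 7 triethyl(prop-2-yn-1-yloxy)silane
Conditions: TESCl, imidazole, CH2Cl2, 0 °C
Reagents that add atoms: chlorotriethylsilane, CC[Si](CC)(CC)Cl
Why: Routine silylation of a primary alcohol; TES is chosen for the future O12 because it can later be cleaved in the presence of TBS ethers.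

Step 4
Reactants: 8 but-2-yne-1,4-diol
Product: 10 4-{[tert-butyl(dimethyl)silyl]oxy}but-2-yn-1-ol, via monosodium alkoxide 9 (not isolated)
Conditions: NaH (1 equiv), THF, rt; then TBSCl, rt
Reagents that add atoms: tert-butyl(chloro)dimethylsilane, CC(C)(C)[Si](C)(C)Cl
Why: Monosilylation of a symmetrical diol through its monosodium alkoxide is a standard desymmetrisation and decides which oxygen becomes O15 (silylated) and which O6 (free).

Step 5
Reactants: 10 4-{[tert-butyl(dimethyl)silyl]oxy}but-2-yn-1-ol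
Product: 12 (2Z)-4-{[tert-butyl(dimethyl)silyl]oxy}-3-iodobut-2-en-1-ol, via cyclic alkenylalanate 11 (not isolated)
Conditions: NaAlH2(OCH2CH2OMe)2, THF, −20→0 °C; then I2, THF, −78 °C
Reagents that add atoms: iodine, II
Why: The same directed trans-hydroalumination–iodination applies; only the free hydroxyl (O6) binds aluminium, so hydride goes to C5 and iodine to C4 cis to C6, and the low temperature should prevent loss of the silyloxy group to an allene.

Step 6
Reactants: 12 (2Z)-4-{[tert-butyl(dimethyl)silyl]oxy}-3-iodobut-2-en-1-ol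
Product: 13 tert-butyl{[(2Z)-2-iodo-4-(triethylsilyloxy)but-2-en-1-yl]oxy}dimethylsilane
Conditions: TESCl, imidazole, CH2Cl2, 0 °C
Reagents that add atoms: chlorotriethylsilane, CC[Si](CC)(CC)Cl
Why: Routine silylation that masks O6 with a group removable later beside the TBS ethers.

Step 7
Reactants: 13 bis-silylated alkenyl iodide; 14 (3-ethoxy-3-oxopropyl)zinc bromide
Product: 15 ethyl (4E)-4-({[tert-butyl(dimethyl)silyl]oxy}methyl)-6-(triethylsilyloxy)hex-4-enoate
Conditions: Pd(PPh3)4 (5 mol %), THF–DMA, 45 °C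
Reagents that add atoms: none
Why: Negishi coupling of a zinc homoenolate with an alkenyl iodide forms C3–C4 with retention of olefin geometry (C3 cis to C6) and tolerates the ester and both silyl ethers.

Step 8
Reactants: 15 ethyl ester
Product: 16 (4E)-4-({[tert-butyl(dimethyl)silyl]oxy}methyl)-N-methoxy-N-methyl-6-(triethylsilyloxy)hex-4-enamide
Conditions: MeNH(OMe)·HCl, i-PrMgCl, THF, −20 °C
Reagents that add atoms: N,O-dimethylhydroxylamine hydrochloride, CNOC.Cl
Why: Aminolysis of the ester by the magnesium amide made in the flask gives the Weinreb amide, the acyl donor that allows clean monoaddition at C1.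

Step 9
Reactants: 16 Weinreb amide; 5 PMB-protected alkenyl iodide
Product: 18 (2Z,7E)-7-({[tert-butyl(dimethyl)silyl]oxy}methyl)-1-[(4-methoxybenzyl)oxy]-3-methyl-9-(triethylsilyloxy)nona-2,7-dien-4-one, via alkenyllithium 17 (not isolated)
Conditions: 5, t-BuLi (2 equiv), Et2O, −78 °C; then 16, −78→0 °C; then H2O
Reagents that add atoms: none
Why: Iodine–lithium exchange proceeds with retention and the alkenyllithium adds once to the Weinreb amide through a chelated tetrahedral intermediate, forming C10–C1 as the (Z)-enone with C8 cis to C1.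

Step 10
Reactants: 18 enone
Product: 19 (2Z,4S,7E)-7-({[tert-butyl(dimethyl)silyl]oxy}methyl)-1-[(4-methoxybenzyl)oxy]-3-methyl-9-(triethylsilyloxy)nona-2,7-dien-4-ol
Conditions: (R)-2-methyl-CBS-oxazaborolidine (0.3 equiv), catecholborane, toluene, −78 °C; then H2O
Reagents that add atoms: none
Why: In this Corey–Bakshi–Shibata reduction the α-methyl alkenyl group acts as the large substituent and the (R)-catalyst should deliver hydride to the face that gives the (1S)-allylic alcohol.

Step 11
Reactants: 19 allylic alcohol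
Product: 20 the C1 TBS ether of 19
Conditions: TBSCl, imidazole, DMF, rt
Reagents that add atoms: tert-butyl(chloro)dimethylsilane, CC(C)(C)[Si](C)(C)Cl
Why: Standard silylation of the secondary allylic alcohol as a robust ether that is carried to the last step.

Step 12
Reactants: 20 fully protected chain
Product: 21 the C6 primary allylic alcohol (TES removed; 1S; 4E; 9Z)
Conditions: PPTS (cat.), MeOH–CH2Cl2, 0 °C
Reagents that add atoms: none
Why: Mild acid methanolysis cleaves a primary TES ether much faster than primary or secondary TBS ethers and leaves the PMB ether alone, so only O6 is freed.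

Step 13
Reactants: 21 C6 alcohol
Product: 22 the C6 enal (C6HO–C5H=C4; CHO cis to C3)
Conditions: MnO2, CH2Cl2, rt
Reagents that add atoms: none
Why: MnO2 oxidises the primary allylic alcohol to the enal under neutral conditions that should leave the C4=C5 geometry, the silyl ethers and the PMB ether untouched.

Step 14
Reactants: 22 enal; 7 triethyl(prop-2-yn-1-yloxy)silane
Product: 24 (4R,5E,9S,10Z)-9-{[tert-butyl(dimethyl)silyl]oxy}-6-({[tert-butyl(dimethyl)silyl]oxy}methyl)-12-[(4-methoxybenzyl)oxy]-10-methyl-1-(triethylsilyloxy)dodeca-5,10-dien-2-yn-4-ol, via alkynylzinc 23 (not isolated)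
Conditions: 7 (3 equiv), ZnMe2 (3 equiv), (S,S)-ProPhenol (20 mol %), Ph3PO (40 mol %), toluene, 0 °C; then 22; then H2O
Reagents that add atoms: none
Why: Zinc–ProPhenol catalysed alkynylation of α,β-unsaturated aldehydes forms C6–C7 by 1,2-addition and sets the (6R) carbinol by ligand control, no nearby stereocentre being present to interfere.

Step 15
Reactants: 24 propargylic alcohol
Product: 26 the (Z)-C11 iodide (C6–OH free; H on C7; I on C11 cis to C6), via cyclic alkenylalanate 25 (not isolated)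
Conditions: NaAlH2(OCH2CH2OMe)2, THF, −20→0 °C; then I2, THF, −78 °C
Reagents that add atoms: iodine, II
Why: The C6 alkoxide directs the trans-hydroalumination so that hydride adds to C7 and aluminium, then iodine, to C11 cis to C6, which fixes the C7=C11 geometry needed for the sigmatropic step.

Step 16
Reactants: 26 iodo alcohol
Product: 27 the C6 TBS ether of 26
Conditions: TBSOTf, 2,6-lutidine, CH2Cl2, −78 °C
Reagents that add atoms: tert-butyldimethylsilyl trifluoromethanesulfonate, CC(C)(C)[Si](C)(C)OS(=O)(=O)C(F)(F)F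
Why: A silyl triflate with a hindered base silylates the crowded doubly allylic alcohol at low temperature without ionising it.

Step 17
Reactants: 27 alkenyl iodide; 28 (tributylstannyl)methanol
Product: 29 (2E,4R,5E,9S,10Z)-4,9-bis{[tert-butyl(dimethyl)silyl]oxy}-6-({[tert-butyl(dimethyl)silyl]oxy}methyl)-12-[(4-methoxybenzyl)oxy]-10-methyl-2-[(triethylsilyloxy)methyl]dodeca-2,5,10-trien-1-ol
Conditions: Pd(PPh3)4 (10 mol %), toluene, 90 °C
Reagents that add atoms: none
Why: Stille coupling of the alkenyl iodide with the hydroxymethyl stannane installs C13 as a free primary alcohol with retention, cis to C6 and thereby distinguished from C12.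

Step 18
Reactants: 29 C13 alcohol
Product: 31 the C13 allylic chloride, via mesylate 30 (not isolated)
Conditions: MsCl, Et3N, CH2Cl2, −30 °C; then LiCl, THF–DMF, 0 °C→rt
Reagents that add atoms: lithium chloride, [Li+].[Cl-]
Why: Mesylation followed by chloride displacement converts the primary allylic alcohol into the chloride by direct SN2 substitution, without allylic transposition or loss of silyl groups.

Step 19
Reactants: 31 PMB-protected chloride
Product: 32 the seco chloro alcohol (C8–OH free; C13–Cl)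
Conditions: DDQ, CH2Cl2–pH 7 buffer, 0 °C
Reagents that add atoms: none
Why: DDQ oxidises the electron-rich PMB ether to an oxocarbenium ion that water hydrolyses, releasing O8–H while the allylic chloride and the silyl ethers should stay intact.

Step 20
Reactants: 32 seco chloro alcohol
Product: 34 (1S,6R)-thirteen-membered cyclic diallylic ether (ring O–C13H2–C11(C12H2OTES)=C7H–C6H(OTBS)–C5H=C4(C15H2OTBS)–C3H2–C2H2–C1H(OTBS)–C10(C14H3)=C9H–C8H2–O; C13 cis to C6; C6 cis to C3; C1 cis to C8), via sodium alkoxide 33 (not isolated)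
Conditions: NaH, Bu4NI (cat.), THF, slow addition to 0.002 M, 45 °C
Reagents that add atoms: none
Why: Intramolecular Williamson etherification (13-exo-tet SN2 at the primary allylic C13) under high dilution closes the thirteen-membered diallylic ether, the three ring-cis olefins holding the chain ends near each other.

Step 21
Reactants: 34 thirteen-membered cyclic diallylic ether
Product: 36 (1R,2Z,4S,7E,9R,10R)-4,9-bis{[tert-butyl(dimethyl)silyl]oxy}-7-({[tert-butyl(dimethyl)silyl]oxy}methyl)-3-methyl-10-[3-(triethylsilyloxy)prop-1-en-2-yl]cyclodeca-2,7-dien-1-ol (target locants 1S;6R;7R;8R), via C8-lithio ether 35 (not isolated)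
Conditions: n-BuLi (3 equiv), THF, −78 °C; then H2O at −78 °C
Reagents that add atoms: none
Why: n-BuLi removes a C8 proton (α to the ring oxygen, allylic to C9=C10) and the α-oxy allyllithium 35 undergoes a concerted suprafacial [2,3]-sigmatropic shift through a five-membered envelope C8–O–C13–C11–C7, in which C8 bonds to C7, O–C13 breaks and the C11=C13 methylene appears. The closest known reaction type is the [2,3]-Wittig ring contraction of thirteen-membered cyclic diallylic ethers to ten-membered germacrane-type homoallylic alcohols. The ten-membered carbocycle thus closes by a transannular bond between two ring atoms that the ether bridge already holds 1,5 to each other (contraction from thirteen to ten), not by an end-to-end cyclisation. C8 relative to C7 (O8 syn to C6 in the C9–C8–C7–C11 zigzag, H7 and H8 cis on the ring) should follow from the olefin geometry, because C6 is cis to C13 on C7=C11 and such (Z)-type allyl termini give the erythro product in [2,3]-Wittig shifts. C7 relative to C6 should follow from allylic strain: H6 eclipses the C7=C11 bond to avoid C13, the bulky O6 silyl ether covers one olefin face and C5 lies on the other, so that C8, which the ring ties to C5, adds anti to O6 and gives the 6R,7R,8R array. The step needs lithiation at C8 and not at C13, at the silyloxy-bearing allylic carbons or at the doubly allylic C6–H; only C8 and C13 flank the Lewis-basic dialkyl ether oxygen that guides the base, C13 is screened by the neighbouring C12 silyloxymethyl group and the cis C6 substituent, a shift started from C13 would have to create a quaternary centre at C10, and −78 °C keeps the [1,2]-shift slow.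

Step 22
Reactants: 36 ten-membered C8 carbinol; 37 (2S)-2-methylbutanoic acid
Product: 39 the C8 (2S)-2-methylbutanoate of 36, via mixed anhydride 38 (not isolated)
Conditions: 37, 2,4,6-trichlorobenzoyl chloride, Et3N, THF, rt; then 36, DMAP, toluene, rt
Reagents that add atoms: none
Why: Yamaguchi esterification acylates the hindered secondary O8–H, the only free hydroxyl, with retention at C8 and should not epimerise the α-stereocentre of the acid.

Step 23
Reactants: 39 C8 ester
Product: 40 the C12 primary allylic alcohol (TES removed)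
Conditions: PPTS (cat.), MeOH–CH2Cl2, 0 °C
Reagents that add atoms: none
Why: Selective methanolysis of the single primary TES ether frees O12 while the three TBS ethers and the ester remain.

Step 24
Reactants: 40 C12 alcohol
Product: 41 the C12 enal (2-substituted acrolein on C7)
Conditions: MnO2, CH2Cl2, rt
Reagents that add atoms: none
Why: MnO2 oxidises the 2-substituted allyl alcohol, the only free hydroxyl, to the α-substituted acrolein without touching the other groups.

Step 25
Reactants: 41 C12 enal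
Product: 42 the C12 acrylic acid
Conditions: NaClO2, NaH2PO4, 2-methyl-2-butene, t-BuOH–H2O, 0 °C→rt
Reagents that add atoms: sodium chlorite, [Na+].[O-]Cl=O
Why: Pinnick oxidation converts enals to acrylic acids chemoselectively, the alkene scavenger protecting the trisubstituted olefins from hypochlorous acid.

Step 26
Reactants: 42 tris-TBS acid
Product: 44 (1S,6R,7R,8R,4E,9Z)-1,15-dihydroxy-8-[(2S)-2-methylbutanoyloxy]germacra-4,9,11(13)-trien-12,6-olide (CNP0526758.1), via trihydroxy acid 43 (not isolated)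
Conditions: HF·pyridine, pyridine, THF, 0 °C→rt
Reagents that add atoms: none
Why: Buffered HF removes the three TBS ethers and the freed O6–H, γ to the C12 acid and held next to it on C7, should close the five-membered α-methylene lactone by 5-exo-trig acyl substitution, O1–H and O15–H being too remote and O8 already acylated.

**Compound list**

1 | but-2-yn-1-ol | CC#CCO | starting material
2 | cyclic alkenylalanate from 1, sodium 2,2-bis(2-methoxyethoxy)-3-methyl-2,5-dihydro-1,2-oxaaluminol-2-uide (formed in the flask) | CC1=CCO[Al-]1(OCCOC)OCCOC.[Na+] | intermediate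
3 | (2Z)-3-iodobut-2-en-1-ol | C/C(I)=C/CO | intermediate
4 | sodium (2Z)-3-iodobut-2-en-1-olate (formed in the flask) | C/C(I)=C/C[O-].[Na+] | intermediate
5 | 1-({[(2Z)-3-iodobut-2-en-1-yl]oxy}methyl)-4-methoxybenzene (C14–C10(I)=C9–C8–OPMB) | C/C(I)=C/COCc1ccc(OC)cc1 | intermediate
6 | prop-2-yn-1-ol | C#CCO | starting material
7 | triethyl(prop-2-yn-1-yloxy)silane (C7≡C11–C12 unit) | C#CCO[Si](CC)(CC)CC | intermediate
8 | but-2-yne-1,4-diol | OCC#CCO | starting material
9 | sodium 4-hydroxybut-2-yn-1-olate (formed in the flask) | [Na+].[O-]CC#CCO | intermediate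
10 | 4-{[tert-butyl(dimethyl)silyl]oxy}but-2-yn-1-ol | OCC#CCO[Si](C)(C)C(C)(C)C | intermediate
11 | cyclic alkenylalanate from 10 (Al on C4, O6 bound to Al; formed in the flask) | CC(C)(C)[Si](C)(C)OCC1=CCO[Al-]1(OCCOC)OCCOC.[Na+] | intermediate
12 | (2Z)-4-{[tert-butyl(dimethyl)silyl]oxy}-3-iodobut-2-en-1-ol (C6H2OH–C5H=C4(I)–C15H2OTBS) | OC/C=C(\I)CO[Si](C)(C)C(C)(C)C | intermediate
13 | tert-butyl{[(2Z)-2-iodo-4-(triethylsilyloxy)but-2-en-1-yl]oxy}dimethylsilane | CC[Si](CC)(CC)OC/C=C(\I)CO[Si](C)(C)C(C)(C)C | intermediate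
14 | (3-ethoxy-3-oxopropyl)zinc bromide | CCOC(=O)CC[Zn]Br | starting material
15 | ethyl (4E)-4-({[tert-butyl(dimethyl)silyl]oxy}methyl)-6-(triethylsilyloxy)hex-4-enoate (C1 ester to C6) | CCOC(=O)CC/C(CO[Si](C)(C)C(C)(C)C)=C\CO[Si](CC)(CC)CC | intermediate
16 | (4E)-4-({[tert-butyl(dimethyl)silyl]oxy}methyl)-N-methoxy-N-methyl-6-(triethylsilyloxy)hex-4-enamide | CON(C)C(=O)CC/C(CO[Si](C)(C)C(C)(C)C)=C\CO[Si](CC)(CC)CC | intermediate
17 | {(2E)-4-[(4-methoxybenzyl)oxy]but-2-en-2-yl}lithium (formed in the flask) | C/C([Li])=C/COCc1ccc(OC)cc1 | intermediate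
18 | (2Z,7E)-7-({[tert-butyl(dimethyl)silyl]oxy}methyl)-1-[(4-methoxybenzyl)oxy]-3-methyl-9-(triethylsilyloxy)nona-2,7-dien-4-one (C8–C9=C10–C1(=O)–C2–C3–C4=C5–C6) | COc1ccc(COC/C=C(/C)C(=O)CC/C(CO[Si](C)(C)C(C)(C)C)=C\CO[Si](CC)(CC)CC)cc1 | intermediate
19 | (2Z,4S,7E)-7-({[tert-butyl(dimethyl)silyl]oxy}methyl)-1-[(4-methoxybenzyl)oxy]-3-methyl-9-(triethylsilyloxy)nona-2,7-dien-4-ol (1S) | CC[Si](CC)(CC)OC/C=C(/CO[Si](C)(C)C(C)(C)C)CC[C@H](O)/C(C)=C\COCc1ccc(OC)cc1 | intermediate
20 | C1 TBS ether of 19 | CC[Si](CC)(CC)OC/C=C(/CO[Si](C)(C)C(C)(C)C)CC[C@H](O[Si](C)(C)C(C)(C)C)/C(C)=C\COCc1ccc(OC)cc1 | intermediate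
21 | (2E,6S,7Z)-6-{[tert-butyl(dimethyl)silyl]oxy}-3-({[tert-butyl(dimethyl)silyl]oxy}methyl)-9-[(4-methoxybenzyl)oxy]-7-methylnona-2,7-dien-1-ol (C6 alcohol) | OC/C=C(/CO[Si](C)(C)C(C)(C)C)CC[C@H](O[Si](C)(C)C(C)(C)C)/C(C)=C\COCc1ccc(OC)cc1 | intermediate
22 | (2E,6S,7Z)-6-{[tert-butyl(dimethyl)silyl]oxy}-3-({[tert-butyl(dimethyl)silyl]oxy}methyl)-9-[(4-methoxybenzyl)oxy]-7-methylnona-2,7-dienal (C6 enal) | O=C/C=C(/CO[Si](C)(C)C(C)(C)C)CC[C@H](O[Si](C)(C)C(C)(C)C)/C(C)=C\COCc1ccc(OC)cc1 | intermediate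
23 | methyl[3-(triethylsilyloxy)prop-1-yn-1-yl]zinc (formed in the flask) | C[Zn]C#CCO[Si](CC)(CC)CC | intermediate
24 | (4R,5E,9S,10Z)-9-{[tert-butyl(dimethyl)silyl]oxy}-6-({[tert-butyl(dimethyl)silyl]oxy}methyl)-12-[(4-methoxybenzyl)oxy]-10-methyl-1-(triethylsilyloxy)dodeca-5,10-dien-2-yn-4-ol (6R propargylic alcohol) | CC[Si](CC)(CC)OCC#C[C@H](O)/C=C(/CO[Si](C)(C)C(C)(C)C)CC[C@H](O[Si](C)(C)C(C)(C)C)/C(C)=C\COCc1ccc(OC)cc1 | intermediate
25 | cyclic alkenylalanate from 24 (Al on C11, O6 bound to Al; formed in the flask) | CC[Si](CC)(CC)OCC1=C[C@@H](/C=C(/CO[Si](C)(C)C(C)(C)C)CC[C@H](O[Si](C)(C)C(C)(C)C)/C(C)=C\COCc2ccc(OC)cc2)O[Al-]1(OCCOC)OCCOC.[Na+] | intermediate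
26 | (2Z,4R,5E,9S,10Z)-9-{[tert-butyl(dimethyl)silyl]oxy}-6-({[tert-butyl(dimethyl)silyl]oxy}methyl)-2-iodo-12-[(4-methoxybenzyl)oxy]-10-methyl-1-(triethylsilyloxy)dodeca-2,5,10-trien-4-ol (I on C11 cis to C6) | CC[Si](CC)(CC)OC/C(I)=C/[C@H](O)/C=C(/CO[Si](C)(C)C(C)(C)C)CC[C@H](O[Si](C)(C)C(C)(C)C)/C(C)=C\COCc1ccc(OC)cc1 | intermediate
27 | C6 TBS ether of 26 | CC[Si](CC)(CC)OC/C(I)=C/[C@H](O[Si](C)(C)C(C)(C)C)/C=C(/CO[Si](C)(C)C(C)(C)C)CC[C@H](O[Si](C)(C)C(C)(C)C)/C(C)=C\COCc1ccc(OC)cc1 | intermediate
28 | (tributylstannyl)methanol | CCCC[Sn](CCCC)(CCCC)CO | starting material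
29 | (2E,4R,5E,9S,10Z)-4,9-bis{[tert-butyl(dimethyl)silyl]oxy}-6-({[tert-butyl(dimethyl)silyl]oxy}methyl)-12-[(4-methoxybenzyl)oxy]-10-methyl-2-[(triethylsilyloxy)methyl]dodeca-2,5,10-trien-1-ol (C13–OH cis to C6) | CC[Si](CC)(CC)OC/C(CO)=C/[C@H](O[Si](C)(C)C(C)(C)C)/C=C(/CO[Si](C)(C)C(C)(C)C)CC[C@H](O[Si](C)(C)C(C)(C)C)/C(C)=C\COCc1ccc(OC)cc1 | intermediate
30 | C13 methanesulfonate of 29 (formed in the flask) | CC[Si](CC)(CC)OC/C(COS(C)(=O)=O)=C/[C@H](O[Si](C)(C)C(C)(C)C)/C=C(/CO[Si](C)(C)C(C)(C)C)CC[C@H](O[Si](C)(C)C(C)(C)C)/C(C)=C\COCc1ccc(OC)cc1 | intermediate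
31 | C13 allylic chloride (29 with C13–OH replaced by Cl) | CC[Si](CC)(CC)OC/C(CCl)=C/[C@H](O[Si](C)(C)C(C)(C)C)/C=C(/CO[Si](C)(C)C(C)(C)C)CC[C@H](O[Si](C)(C)C(C)(C)C)/C(C)=C\COCc1ccc(OC)cc1 | intermediate
32 | seco chloro alcohol (31 without PMB; C8–OH, C13–Cl) | CC[Si](CC)(CC)OC/C(CCl)=C/[C@H](O[Si](C)(C)C(C)(C)C)/C=C(/CO[Si](C)(C)C(C)(C)C)CC[C@H](O[Si](C)(C)C(C)(C)C)/C(C)=C\CO | intermediate
33 | sodium C8 alkoxide of 32 (formed in the flask) | CC[Si](CC)(CC)OC/C(CCl)=C/[C@H](O[Si](C)(C)C(C)(C)C)/C=C(/CO[Si](C)(C)C(C)(C)C)CC[C@H](O[Si](C)(C)C(C)(C)C)/C(C)=C\C[O-].[Na+] | intermediate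
34 | (1S,6R)-thirteen-membered cyclic diallylic ether, O bridging C8 and C13; 1-OTBS, 6-OTBS, 15-OTBS, 12-OTES; three ring-cis olefins | O1C/C(CO[Si](CC)(CC)CC)=C\[C@H](O[Si](C)(C)C(C)(C)C)/C=C(/CO[Si](C)(C)C(C)(C)C)CC[C@H](O[Si](C)(C)C(C)(C)C)/C(C)=C\C1 | intermediate
35 | C8-lithio derivative of 34 (formed in the flask) | O1C/C(CO[Si](CC)(CC)CC)=C\[C@H](O[Si](C)(C)C(C)(C)C)/C=C(/CO[Si](C)(C)C(C)(C)C)CC[C@H](O[Si](C)(C)C(C)(C)C)/C(C)=C\C1[Li] | intermediate
36 | (1R,2Z,4S,7E,9R,10R)-4,9-bis{[tert-butyl(dimethyl)silyl]oxy}-7-({[tert-butyl(dimethyl)silyl]oxy}methyl)-3-methyl-10-[3-(triethylsilyloxy)prop-1-en-2-yl]cyclodeca-2,7-dien-1-ol (target locants 1S,6R,7R,8R; C8–OH free) | C=C(CO[Si](CC)(CC)CC)[C@H]1[C@H](O[Si](C)(C)C(C)(C)C)/C=C(/CO[Si](C)(C)C(C)(C)C)CC[C@H](O[Si](C)(C)C(C)(C)C)/C(C)=C\[C@H]1O | intermediate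
37 | (2S)-2-methylbutanoic acid | CC[C@H](C)C(=O)O | starting material
38 | (2S)-2-methylbutanoic 2,4,6-trichlorobenzoic anhydride (formed in the flask) | CC[C@H](C)C(=O)OC(=O)c1c(Cl)cc(Cl)cc1Cl | intermediate
39 | C8 (2S)-2-methylbutanoate of 36 | C=C(CO[Si](CC)(CC)CC)[C@H]1[C@H](O[Si](C)(C)C(C)(C)C)/C=C(/CO[Si](C)(C)C(C)(C)C)CC[C@H](O[Si](C)(C)C(C)(C)C)/C(C)=C\[C@H]1OC(=O)[C@@H](C)CC | intermediate
40 | C12 alcohol (39 without TES) | C=C(CO)[C@H]1[C@H](O[Si](C)(C)C(C)(C)C)/C=C(/CO[Si](C)(C)C(C)(C)C)CC[C@H](O[Si](C)(C)C(C)(C)C)/C(C)=C\[C@H]1OC(=O)[C@@H](C)CC | intermediate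
41 | C12 enal | C=C(C=O)[C@H]1[C@H](O[Si](C)(C)C(C)(C)C)/C=C(/CO[Si](C)(C)C(C)(C)C)CC[C@H](O[Si](C)(C)C(C)(C)C)/C(C)=C\[C@H]1OC(=O)[C@@H](C)CC | intermediate
42 | C12 acrylic acid, tris-TBS ether | C=C(C(=O)O)[C@H]1[C@H](O[Si](C)(C)C(C)(C)C)/C=C(/CO[Si](C)(C)C(C)(C)C)CC[C@H](O[Si](C)(C)C(C)(C)C)/C(C)=C\[C@H]1OC(=O)[C@@H](C)CC | intermediate
43 | 1,6,15-trihydroxy C12 acid (formed in the flask) | C=C(C(=O)O)[C@H]1[C@H](O)/C=C(/CO)CC[C@H](O)/C(C)=C\[C@H]1OC(=O)[C@@H](C)CC | intermediate
44 | (1S,6R,7R,8R,4E,9Z)-1,15-dihydroxy-8-[(2S)-2-methylbutanoyloxy]germacra-4,9,11(13)-trien-12,6-olide (CNP0526758.1) | C=C1C(=O)O[C@@H]2/C=C(/CO)CC[C@H](O)/C(C)=C\[C@@H](OC(=O)[C@@H](C)CC)[C@@H]12 | target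

**Step count and risks**

Total steps: 26. Longest linear sequence: 23 (steps 4–26, from but-2-yne-1,4-diol); steps 1–2 and step 3 are side branches.

Steps most likely to fail:

1. Step 21. The base may lithiate C13 or a silyloxy-bearing allylic carbon instead of C8, a [1,2]-shift may compete, or C8 may add to the face of C7=C11 syn to O6. The fallback makes the C7–C8 bond by carbonyl allylation instead of through an α-oxy carbanion. It sets out from seco chloro alcohol 32: MnO2 (CH2Cl2, rt) should give the (9Z)-enal chloride F1. Slow addition of F1 to CrCl2 in THF at high dilution should convert the allylic chloride into the allylchromium species F2, which adds through its γ-carbon C7 to the C8 aldehyde (intramolecular Nozaki–Hiyama allylation). This closes the ten-membered ring with the C11=C13 methylene in place and comes back to the route at 36, bypassing the thirteen-membered ether. The C7/C8 diastereoselectivity of this ring closure is not predictable, so 36 would have to be separated and its configuration proven before going on.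

2. Step 20. Oligomerisation may outrun ring closure, or the O1 silyl group may migrate to the C8 alkoxide and a smaller ether ring may then close. The fallback closes the ring at carbon instead of at oxygen. It sets out from alkenyl iodide 27: DDQ (CH2Cl2–pH 7 buffer, 0 °C) should give the C8 alcohol F3. NaH in THF should give its sodium alkoxide F4, which (iodomethyl)tributylstannane should alkylate to the stannylmethyl ether F5, in which the O–C13 bond already exists. An intramolecular Stille coupling between C13–Sn and C11–I (Pd2(dba)3, AsPh3, NMP, high dilution, 60 °C) should then form C11–C13, close the thirteen-membered ring and come back to the route at 34.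

3. Step 14. The enantioselectivity may be low with a β,β-disubstituted enal, or the enal may isomerise about C4=C5 under the zinc conditions. The fallback sets C6 by reduction instead of by addition. It sets out from enal 22: the lithium acetylide F6 (from 7 and n-BuLi, THF, −78 °C) should add to give the C6-epimeric propargylic alcohols F7. MnO2 should oxidise them to the alkenyl alkynyl ketone F8. Asymmetric transfer hydrogenation with RuCl[(R,R)-TsDPEN](p-cymene) in 2-propanol, which reduces ynones at the carbonyl only, should then give the (6R)-alcohol and come back to the route at 24; the catalyst enantiomer is chosen by analogy with alkyl alkynyl ketones.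

**Further compounds**

F1 | step 21 | (9Z)-enal chloride, 32 with C8 oxidised to the aldehyde | CC[Si](CC)(CC)OC/C(CCl)=C/[C@H](O[Si](C)(C)C(C)(C)C)/C=C(/CO[Si](C)(C)C(C)(C)C)CC[C@H](O[Si](C)(C)C(C)(C)C)/C(C)=C\C=O
F2 | step 21 | allylchromium dichloride from F1 (Cr on C13) | CC[Si](CC)(CC)OC/C(C[Cr](Cl)Cl)=C/[C@H](O[Si](C)(C)C(C)(C)C)/C=C(/CO[Si](C)(C)C(C)(C)C)CC[C@H](O[Si](C)(C)C(C)(C)C)/C(C)=C\C=O
F3 | step 20 | C8 alcohol from 27 (PMB removed, C11 iodide kept) | CC[Si](CC)(CC)OC/C(I)=C/[C@H](O[Si](C)(C)C(C)(C)C)/C=C(/CO[Si](C)(C)C(C)(C)C)CC[C@H](O[Si](C)(C)C(C)(C)C)/C(C)=C\CO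
F4 | step 20 | sodium C8 alkoxide of F3 | CC[Si](CC)(CC)OC/C(I)=C/[C@H](O[Si](C)(C)C(C)(C)C)/C=C(/CO[Si](C)(C)C(C)(C)C)CC[C@H](O[Si](C)(C)C(C)(C)C)/C(C)=C\C[O-].[Na+]
F5 | step 20 | O8 (tributylstannyl)methyl ether of F3 | CC[Si](CC)(CC)OC/C(I)=C/[C@H](O[Si](C)(C)C(C)(C)C)/C=C(/CO[Si](C)(C)C(C)(C)C)CC[C@H](O[Si](C)(C)C(C)(C)C)/C(C)=C\COC[Sn](CCCC)(CCCC)CCCC
F6 | step 14 | [3-(triethylsilyloxy)prop-1-yn-1-yl]lithium | [Li]C#CCO[Si](CC)(CC)CC
F7 | step 14 | C6-epimeric mixture of propargylic alcohols (24 and its 6-epimer) | CC[Si](CC)(CC)OCC#CC(O)/C=C(/CO[Si](C)(C)C(C)(C)C)CC[C@H](O[Si](C)(C)C(C)(C)C)/C(C)=C\COCc1ccc(OC)cc1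
F8 | step 14 | C6 alkenyl alkynyl ketone | CC[Si](CC)(CC)OCC#CC(=O)/C=C(/CO[Si](C)(C)C(C)(C)C)CC[C@H](O[Si](C)(C)C(C)(C)C)/C(C)=C\COCc1ccc(OC)cc1
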